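The earlier runs and the new flask were computed for an exercise.

How much does the rate of making product at 50% conversion in this flask change with the enzyme charged, given that the product stops climbing?

| flask | substrate | enzyme | remark |
|---|---|---|---|
| noon | 0.050 M | 5 µM | the very flask that is asked about, followed so far |
| flask | 0.050 M | 5.0 µM |  |

- noon (time / min: product / %): 5.00: 42; 15.0: 71; 25.0: 84; 40.0: 83; 60.0: 82; 80.0: 84

(readings scatter by 2 percentage points)

- no earlier run changes the charge of enzyme; that part of a forecast is a guess

1. apparent order in enzyme when 50% of the substrate are converted (percent change of the rate of making product for one percent more enzyme charged)
2. factor on the rate of making product when 50% of the substrate are converted if enzyme is charged twice over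

The readings of the noon run from 25.0 min on average 83.2%, so I first asked what enzyme death (catalyst deactivation) would need to produce that stop. I supposed that [substrate] falls first-order at a rate proportional to [enzyme], and that [enzyme] decays exponentially. Integrating that rate, the logarithm of charged over remaining [substrate] climbs exponentially to a ceiling, here 1.79, which is proportional to the enzyme charged. The reading at 15.0 min then gives 0.0787 /min, the demanded death constant: the decay constant of [enzyme] that this stop needs if enzyme death causes it.

Does that curve fit the later readings? At 25.0 min it gives 78.5%, but the reading is higher, by 5.5 percentage points, or 2.75 standard deviations. Enzyme death would give an order of 1.63 and a factor of 2.63. On this single reading I set it aside and guessed an order of 1 and a factor of 2.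

The forecast differed from my guess, with order 1.5 (0.95 to 2.6) and factor 2.6 (1.9 to 3.6), on the ground that “Both explanations are plausible, and I weight them about equally”.

    substrate + enzyme → product + enzyme, rate k1*[substrate]*[enzyme]/(1 + ([substrate]/Km1)) (0.0610 M, k = 35000 /M/min)
    2 substrate → homo dimer (k = 0.500 /M/min)
    enzyme → spent catalyst (k = 0.00680 /min)

The flask gives an order of 1.0 and a factor of 2.03, so the forecast stood above both. At 0.400 h the flask held substrate 2.87%, product 80.0% and homo dimer 17.2%. The demanded death constant of 4.72 /h, larger than the rate constant 0.41 /h with which the flask loses its enzyme, would have left 15.1% of the enzyme at that time, against 84.9% in the flask.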